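## Retrosynthetic overview

- Target ⇐ C3–O acylation and C11–O Mitsunobu etherification (umbelliferone) of an ent-3-hydroxyalbicanol diol. The C8=C12 exocyclic alkene and C9–H come from deconjugative protonation of a Δ8(9)-11-ester.
- Ring A (C1, C2, C3, C4, C5, C10) is closed at the C3–C4 bond: hydrogen-atom transfer to an isopropenyl group on C5 gives the C4 tertiary radical, which adds 6-exo-dig to a nitrile carbon (C3) on the C10 side chain; hydrolysis gives the 4,4-dimethyl-3-ketone.
- Enabling feature: the gem-dimethyl quaternary carbon C4 of ring A next to the oxygen-bearing C3. C4(CH3)2 is an isopropenyl group plus one hydrogen atom, and C3–O is a nitrile carbon.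
- Ring B with its isopropenyl group at C5 is (S)-carvone. The C10 quaternary centre comes from methylation then allylation of its kinetic enolate (chain trans to isopropenyl, hence the trans ring fusion); C11 comes from carbonylation of the C9 enol triflate.
- Ring order: coumarin rings (bought as umbelliferone), ring B (bought as carvone), ring A (formed in the route).

Key step: step 7

Remark on the chemistry: drimane numbering is used for the bicyclic compounds (ring A = C1–C5 and C10, ring B = C5–C10, C11 = CH2O, C12 = exocyclic CH2). The target is (3R,5S,9R,10R), the ent-drimane series with a trans ring fusion and C10–CH3, C9–CH2O and C3–O on one face. This maps onto (S)-(+)-carvone.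

## Route

Step 1
Reactants: 1 (S)-(+)-carvone
Product: 3 (5S,6R)-6-methylcarvone (methyl trans to isopropenyl, with some cis epimer), via lithium dienolate 2 (not isolated)
Conditions: LiN(i-Pr)2, THF, −78 °C; then MeI, −78 to 0 °C
Reagents that add atoms: iodomethane, CI
Why: Kinetic deprotonation of the enone occurs at the α' carbon (the future C10) and the cross-conjugated enolate is C-methylated (enolate alkylation); the new centre is planarised again in step 2, so its epimer ratio does not matter.

Step 2
Reactants: 3 (5S,6R)-6-methylcarvone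
Product: 5 (5R,6R)-6-allyl-2,6-dimethyl-5-(prop-1-en-2-yl)cyclohex-2-en-1-one (allyl trans, methyl cis to isopropenyl), via lithium enolate 4 (not isolated)
Conditions: LiN(i-Pr)2, THF, −78 °C; then allyl bromide, −78 to 0 °C
Reagents that add atoms: allyl bromide, C=CCBr
Why: Second kinetic enolate alkylation, in which A(1,2) strain with the enolate methyl turns the neighbouring isopropenyl group pseudoaxial so that allyl bromide enters on the opposite face, setting the quaternary centre (future C10) with the chain trans to the C5 substituent, the relationship that becomes the trans ring fusion.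

Step 3
Reactants: 5 the allyl ketone
Product: 6 3-[(1R,6R)-1,3-dimethyl-2-oxo-6-(prop-1-en-2-yl)cyclohex-3-en-1-yl]propanal
Conditions: PdCl2(PhCN)2 (cat.), CuCl2·2H2O (cat.), AgNO2 (cat.), O2 (1 atm), t-BuOH/MeNO2, rt
Reagents that add atoms: dioxygen, O=O
Why: Nitrite-modified, aldehyde-selective (anti-Markovnikov) Wacker oxidation should touch only the monosubstituted allyl alkene, because the 1,1-disubstituted isopropenyl and the enone alkenes are inert under these conditions and the neopentyl position of the allyl group disfavours attack at its internal carbon.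

Step 4
Reactants: 6 the keto aldehyde
Product: 7 3-[(1R,6R)-1,3-dimethyl-2-oxo-6-(prop-1-en-2-yl)cyclohex-3-en-1-yl]propanenitrile
Conditions: I2, 28% aq. NH3, THF, rt
Reagents that add atoms: ammonia, N
Why: Oxidative conversion of an aldehyde to a nitrile (aldimine formation, N-iodination, loss of HI) is mild enough to leave the hindered enone and both stereocentres untouched.

Step 5
Reactants: 7 the enone nitrile
Product: 9 (5R,6R)-6-(2-cyanoethyl)-2,6-dimethyl-5-(prop-1-en-2-yl)cyclohex-1-en-1-yl trifluoromethanesulfonate, via lithium enolate 8 (not isolated)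
Conditions: LiBH(s-Bu)3, THF, −78 °C; then PhNTf2, −78 °C to rt
Reagents that add atoms: N-phenylbis(trifluoromethanesulfonimide), O=S(=O)(N(c1ccccc1)S(=O)(=O)C(F)(F)F)C(F)(F)F
Why: Conjugate (1,4) hydride reduction of the enone, which has an unsubstituted β-carbon, gives the C8=C9 enolate regiospecifically, and O-triflation fixes it as the enol triflate; the nitrile does not react at −78 °C.

Step 6
Reactants: 9 the enol triflate
Product: 10 methyl (5R,6R)-6-(2-cyanoethyl)-2,6-dimethyl-5-(prop-1-en-2-yl)cyclohex-1-ene-1-carboxylate
Conditions: Pd(OAc)2 (cat.), 1,3-bis(diphenylphosphino)propane, CO (1 atm), MeOH, Et3N, DMF, 70 °C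
Reagents that add atoms: carbon monoxide, [C-]#[O+]; methanol, CO
Why: Palladium-catalysed methoxycarbonylation of an enol triflate (oxidative addition to zerovalent palladium, CO insertion, methanolysis) installs C11 on C9, and insertion of the acylpalladium into the isopropenyl group would need a bridgehead alkene and should not compete.

Step 7
Reactants: 10 the isopropenyl nitrile ester
Product: 12 methyl (5S,10R)-3-oxodrim-8-en-11-oate (ent series, trans-fused), via ketimine 11 (not isolated)
Conditions: Fe(acac)3 (0.3 equiv), PhSiH3, EtOH (0.02 M), 60 °C; then 1 M aq. HCl, THF, rt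
Reagents that add atoms: water, O
Why: The iron hydride generated from Fe(acac)3 and PhSiH3 transfers a hydrogen atom to the CH2 terminus of the isopropenyl group, which becomes the second methyl on C4 and leaves a nucleophilic tertiary radical at C4. This radical adds to the nitrile carbon in a 6-exo-dig closure that forms the C3–C4 bond and ring A, and the iminyl radical is reduced to ketimine 11, which acid hydrolyses to the C3 ketone. The closest known reaction type is the iron-catalysed hydrogen-atom-transfer cyclisation of alkene-tethered nitriles to α-quaternary cycloalkanones, itself a descendant of tin hydride radical cyclisations onto cyano groups. No new stereocentre is formed (C4 carries two methyls, C3 is sp2); the trans ring fusion is inherited from the trans C5/C10 substituents set in step 2, whose diequatorial conformer holds the radical and the nitrile gauche as a chair-like closure requires. The step needs chemoselective hydrogen-atom transfer and cyclisation faster than reduction of the radical. The first is secured because the isopropenyl group is the only electron-neutral 1,1-disubstituted alkene (the tetrasubstituted enoate alkene is inert). The second is helped by the rigid ring B template and high dilution, and the only other closure, onto the fully substituted C8, would give a strained bicyclo[2.2.1]heptane.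

Step 8
Reactants: 12 the conjugated keto ester
Product: 14 methyl (5S,9R,10R)-3-oxodrim-8(12)-en-11-oate, via dilithium bis-enolate 13 (not isolated)
Conditions: LiN(i-Pr)2 (2.5 equiv), THF/DMPU, −78 to −30 °C; then AcOH, THF, −78 °C
Reagents that add atoms: none
Why: Deconjugative protonation of an ester dienolate: base removes a C12 methyl proton (the γ-carbon cis to the ester carbonyl) besides enolising the C3 ketone, and kinetic α-protonation at C9 from the face opposite the axial C10 methyl should leave the C8=C12 exocyclic alkene and the ester equatorial, cis to C10–CH3.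

Step 9
Reactants: 14 the deconjugated keto ester
Product: 15 (3R,5S,9R,10R)-drim-8(12)-ene-3,11-diol (ent-3-hydroxyalbicanol)
Conditions: LiAlH4, THF, 0 °C to rt
Reagents that add atoms: none
Why: Hydride reduction takes the ester to the primary alcohol and the 4,4-dimethyl-3-ketone to the alcohol by axial hydride delivery on the face away from the axial C4 and C10 methyls, which should give mainly the equatorial (3R) alcohol as is usual for such ketones.

Step 10
Reactants: 15 the diol; 16 umbelliferone (7-hydroxycoumarin)
Product: 17 7-{[(3R,5S,9R,10R)-3-hydroxydrim-8(12)-en-11-yl]oxy}-2H-chromen-2-one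
Conditions: PPh3, DIAD, THF, 0 to 50 °C
Reagents that add atoms: none
Why: Mitsunobu etherification, in which the acidic phenol displaces the oxyphosphonium of the primary C11 alcohol, while the secondary C3 alcohol flanked by the gem-dimethyl carbon is too hindered to be activated; no stereocentre is involved.

Step 11
Reactants: 17 the hydroxy aryl ether
Product: 18 the target, (3R,5S,9R,10R)-11-[(2-oxo-2H-chromen-7-yl)oxy]drim-8(12)-en-3-yl 3-methylbutanoate
Conditions: 3-methylbutanoyl chloride, pyridine, DMAP (cat.), CH2Cl2, 0 °C to rt
Reagents that add atoms: 3-methylbutanoyl chloride, CC(C)CC(=O)Cl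
Why: DMAP-catalysed acylation of the remaining equatorial secondary alcohol proceeds with retention at C3 and does not affect the coumarin lactone or the exocyclic alkene.

## Compound list

1 | (S)-(+)-carvone | CC1=CC[C@H](C(C)=C)CC1=O | starting material
2 | lithium dienolate of carvone | [Li+].CC1=CC[C@H](C(C)=C)C=C1[O-] | intermediate
3 | (5S,6R)-6-methylcarvone (trans; major epimer) | CC1=CC[C@H](C(C)=C)[C@@H](C)C1=O | intermediate
4 | lithium enolate of 6-methylcarvone | [Li+].CC1=CC[C@H](C(C)=C)C(C)=C1[O-] | intermediate
5 | (5R,6R)-6-allyl-2,6-dimethyl-5-(prop-1-en-2-yl)cyclohex-2-en-1-one | CC1=CC[C@H](C(C)=C)[C@@](C)(CC=C)C1=O | intermediate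
6 | 3-[(1R,6R)-1,3-dimethyl-2-oxo-6-(prop-1-en-2-yl)cyclohex-3-en-1-yl]propanal | CC1=CC[C@H](C(C)=C)[C@@](C)(CCC=O)C1=O | intermediate
7 | 3-[(1R,6R)-1,3-dimethyl-2-oxo-6-(prop-1-en-2-yl)cyclohex-3-en-1-yl]propanenitrile | CC1=CC[C@H](C(C)=C)[C@@](C)(CCC#N)C1=O | intermediate
8 | lithium enolate from 1,4-reduction of 7 | [Li+].CC=1CC[C@H](C(C)=C)[C@@](C)(CCC#N)C=1[O-] | intermediate
9 | (5R,6R)-6-(2-cyanoethyl)-2,6-dimethyl-5-(prop-1-en-2-yl)cyclohex-1-en-1-yl trifluoromethanesulfonate | CC=1CC[C@H](C(C)=C)[C@@](C)(CCC#N)C=1OS(=O)(=O)C(F)(F)F | intermediate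
10 | methyl (5R,6R)-6-(2-cyanoethyl)-2,6-dimethyl-5-(prop-1-en-2-yl)cyclohex-1-ene-1-carboxylate | CC=1CC[C@H](C(C)=C)[C@@](C)(CCC#N)C=1C(=O)OC | intermediate
11 | methyl (5S,10R)-3-iminodrim-8-en-11-oate (ketimine) | CC=1CC[C@@H]2C(C)(C)C(=N)CC[C@@]2(C)C=1C(=O)OC | intermediate
12 | methyl (5S,10R)-3-oxodrim-8-en-11-oate | CC=1CC[C@@H]2C(C)(C)C(=O)CC[C@@]2(C)C=1C(=O)OC | intermediate
13 | dilithium bis-enolate of 12 (C2=C3 enolate and C9=C11, C8=C12 dienolate) | [Li+].[Li+].C=C1CC[C@@H]2C(C)(C)C([O-])=CC[C@@]2(C)C1=C([O-])OC | intermediate
14 | methyl (5S,9R,10R)-3-oxodrim-8(12)-en-11-oate | C=C1CC[C@@H]2C(C)(C)C(=O)CC[C@@]2(C)[C@@H]1C(=O)OC | intermediate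
15 | (3R,5S,9R,10R)-drim-8(12)-ene-3,11-diol | C=C1CC[C@@H]2C(C)(C)[C@H](O)CC[C@@]2(C)[C@@H]1CO | intermediate
16 | umbelliferone (7-hydroxy-2H-chromen-2-one) | Oc1ccc2ccc(=O)oc2c1 | starting material
17 | 7-{[(3R,5S,9R,10R)-3-hydroxydrim-8(12)-en-11-yl]oxy}-2H-chromen-2-one | C=C1CC[C@@H]2C(C)(C)[C@H](O)CC[C@@]2(C)[C@@H]1COc1ccc2ccc(=O)oc2c1 | intermediate
18 | (3R,5S,9R,10R)-11-[(2-oxo-2H-chromen-7-yl)oxy]drim-8(12)-en-3-yl 3-methylbutanoate (CNP0295317.1) | C=C1CC[C@@H]2C(C)(C)[C@H](OC(=O)CC(C)C)CC[C@@]2(C)[C@@H]1COc1ccc2ccc(=O)oc2c1 | target

## Step count and risks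

Total step count: 11. Longest linear sequence: 11 steps (1 to 18); umbelliferone 16 enters in step 10.

Steps most likely to fail:

1. Step 7 (key step). The tertiary C4 radical may be consumed before it closes onto the nitrile: by reduction, by 1,5-hydrogen transfer from the α-cyano methylene, or by back-transfer to the isopropylidene isomer. The uncyclised isopropyl ester would then accumulate. Fallback, setting out from 10: Markovnikov hydrobromination of the isopropenyl group (HBr, CH2Cl2, −40 °C; the enoate alkene is deactivated) should give the tertiary bromide methyl (5S,6R)-5-(2-bromopropan-2-yl)-6-(2-cyanoethyl)-2,6-dimethylcyclohex-1-ene-1-carboxylate F1. Slow addition of Bu3SnH with AIBN in refluxing benzene then generates the same C4 radical by bromine abstraction, in a chain in which the concentration of the hydrogen donor is set by the addition rate. It closes 6-exo onto the cyano group (classical tin hydride cyclisation onto nitriles), and acid work-up of ketimine 11 comes back to the route at 12.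

2. Step 8. Deprotonation may occur at the ring carbon C7 instead of C12, or protonation at the γ-position, so that the endocyclic Δ7 isomer or the conjugated ester forms instead of the exocyclic alkene. Fallback, setting out from 12: NaBH4 (MeOH, 0 °C) reduces only the C3 ketone, giving methyl (3R,5S,10R)-3-hydroxydrim-8-en-11-oate F2; the ketone is removed first because an α,α-dimethyl ketone would undergo Norrish cleavage. Irradiation at 254 nm (MeOH, catalytic 1,2-dimethylimidazole) effects photodeconjugation: the 1,5-hydrogen shift of the excited enoate can take hydrogen only from C12, the γ-carbon cis to the carbonyl, giving the dienol methyl ketene hemiacetal F3. This ketonises by protonation at C9 on the face away from the C10 methyl to methyl (3R,5S,9R,10R)-3-hydroxydrim-8(12)-en-11-oate F4. LiAlH4 reduction of F4 comes back to the route at 15.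

3. Step 3. Markovnikov attack giving the methyl ketone, or migration of the alkene, may compete with anti-Markovnikov oxidation. Fallback, setting out from 5: the enone is masked first by conjugate reduction and triflation (LiBH(s-Bu)3, then PhNTf2), through the lithium enolate of the 1,4-reduced allyl ketone F5, to (5R,6R)-6-allyl-2,6-dimethyl-5-(prop-1-en-2-yl)cyclohex-1-en-1-yl trifluoromethanesulfonate F6. Hydroboration with disiamylborane, which prefers the monosubstituted alkene over isopropenyl, gives the alkyl(disiamyl)borane F7, and NaBO3·4H2O oxidises it to the primary alcohol (5R,6R)-6-(3-hydroxypropyl)-2,6-dimethyl-5-(prop-1-en-2-yl)cyclohex-1-en-1-yl trifluoromethanesulfonate F8. TEMPO/PhI(OAc)2/NH4OAc converts this alcohol directly into the nitrile, coming back to the route at 9.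

Further compounds
F1 | step 7 | methyl (5S,6R)-5-(2-bromopropan-2-yl)-6-(2-cyanoethyl)-2,6-dimethylcyclohex-1-ene-1-carboxylate | CC=1CC[C@H](C(C)(C)Br)[C@@](C)(CCC#N)C=1C(=O)OC
F2 | step 8 | methyl (3R,5S,10R)-3-hydroxydrim-8-en-11-oate | CC=1CC[C@@H]2C(C)(C)[C@H](O)CC[C@@]2(C)C=1C(=O)OC
F3 | step 8 | dienol (methyl ketene hemiacetal) from photoenolisation of F2, not isolated | C=C1CC[C@@H]2C(C)(C)[C@H](O)CC[C@@]2(C)C1=C(O)OC
F4 | step 8 | methyl (3R,5S,9R,10R)-3-hydroxydrim-8(12)-en-11-oate | C=C1CC[C@@H]2C(C)(C)[C@H](O)CC[C@@]2(C)[C@@H]1C(=O)OC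
F5 | step 3 | lithium enolate from 1,4-reduction of 5, not isolated | [Li+].CC=1CC[C@H](C(C)=C)[C@@](C)(CC=C)C=1[O-]
F6 | step 3 | (5R,6R)-6-allyl-2,6-dimethyl-5-(prop-1-en-2-yl)cyclohex-1-en-1-yl trifluoromethanesulfonate | CC=1CC[C@H](C(C)=C)[C@@](C)(CC=C)C=1OS(=O)(=O)C(F)(F)F
F7 | step 3 | alkyl(disiamyl)borane from hydroboration of F6, not isolated | CC=1CC[C@H](C(C)=C)[C@@](C)(CCCB(C(C)C(C)C)C(C)C(C)C)C=1OS(=O)(=O)C(F)(F)F
F8 | step 3 | (5R,6R)-6-(3-hydroxypropyl)-2,6-dimethyl-5-(prop-1-en-2-yl)cyclohex-1-en-1-yl trifluoromethanesulfonate | CC=1CC[C@H](C(C)=C)[C@@](C)(CCCO)C=1OS(=O)(=O)C(F)(F)F
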